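**Plan**

- Retrosynthetic cuts, in order: the three O–benzyl bonds; the side chain (the C–H pair at its benzylic centre, back to an (E)-alkene, then the aryl–C(sp2) bond ortho to the phenol oxygen, back to an aryl bromide); C3–C4 of the tetrahydrofuran together with one C–H of each methyl group; the C2–O bond of the resulting diallyl ether.
- Enabling feature: in the tetrahydrofuran ring C3 and C4 each carry a methyl group and each is flanked by an aryl-bearing ether carbon (C2, C5). Cutting C3–C4 therefore leaves two 1-arylallyl groups on the ring oxygen, and their vinyl CH2 termini are the two methyl carbons.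
- Forward: two benzyloxybenzaldehydes become an (S)-allylic alcohol and a cinnamyl carbonate; an iridium-catalysed branched etherification joins them at C2–O; the hydrogen-atom-transfer radical cyclisation forms C3–C4 and closes the only new ring; the side chain is then coupled on, hydrogenated, and the phenols are freed.
- Stereochemistry: C5 from a lipase resolution; C2 from the chiral iridium allylation catalyst; C3 and C4 from the chair-like 5-exo transition state with both aryl groups pseudo-equatorial; the side-chain centre from iridium-catalysed asymmetric hydrogenation of the (E)-alkene.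

Key step: step 7

Assumption: the sense of induction of the chiral iridium catalysts in steps 6 and 11 is taken from the parent cinnamyl carbonate and (E)-1,2-diphenylpropene cases; should either centre form with the opposite sense, the mirror-image ligand would be used.

**Route**

Step 1
Reactants: 1 4-(benzyloxy)benzaldehyde; 2 vinylmagnesium bromide
Product: 3 rac-1-[4-(benzyloxy)phenyl]prop-2-en-1-ol
Conditions: THF, −78 to 0 °C; aq. NH4Cl
Reagents that add atoms: none
Why: Grignard 1,2-addition of the vinyl nucleophile to the aryl aldehyde should give the racemic secondary allylic alcohol, and the near-neutral quench avoids allylic transposition of the electron-rich carbinol.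

Step 2
Reactants: 3 rac-1-[4-(benzyloxy)phenyl]prop-2-en-1-ol
Product: 4 (S)-1-[4-(benzyloxy)phenyl]prop-2-en-1-ol
Conditions: Novozym 435 (immobilised Candida antarctica lipase B), vinyl acetate, MTBE, 30 °C, run to just past half conversion; chromatography
Reagents that add atoms: none
Why: Lipase-catalysed kinetic resolution by transesterification should acetylate the (R)-enantiomer (aryl as the large group, vinyl as the medium group) and leave the (S)-alcohol, which fixes the future C5 centre.

Step 3
Reactants: 5 4-(benzyloxy)-3-bromobenzaldehyde; 6 ethyl (triphenylphosphoranylidene)acetate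
Product: 7 ethyl (E)-3-[4-(benzyloxy)-3-bromophenyl]prop-2-enoate
Conditions: toluene, 80 °C
Reagents that add atoms: none
Why: Wittig olefination of an aryl aldehyde with a stabilised ylide should give the (E)-cinnamate without base, so the aryl bromide and benzyl ether are untouched.

Step 4
Reactants: 7 ethyl (E)-3-[4-(benzyloxy)-3-bromophenyl]prop-2-enoate
Product: 8 (E)-3-[4-(benzyloxy)-3-bromophenyl]prop-2-en-1-ol
Conditions: i-Bu2AlH (2.2 equiv), CH2Cl2, −78 °C; aq. potassium sodium tartrate
Reagents that add atoms: none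
Why: 1,2-Reduction of the unsaturated ester by the aluminium hydride at low temperature should give the cinnamyl alcohol with the alkene geometry and the aryl bromide intact.

Step 5
Reactants: 8 (E)-3-[4-(benzyloxy)-3-bromophenyl]prop-2-en-1-ol
Product: 9 tert-butyl (E)-3-[4-(benzyloxy)-3-bromophenyl]allyl carbonate
Conditions: Boc2O, Bu4NHSO4 (cat.), aq. NaOH, CH2Cl2, 0 °C to rt
Reagents that add atoms: di-tert-butyl dicarbonate (Boc2O), CC(C)(C)OC(=O)OC(=O)OC(C)(C)C
Why: Phase-transfer O-acylation of the primary allylic alcohol should give the tert-butyl carbonate, a leaving group that ionises readily on iridium and resists transesterification by alkoxides.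

Step 6
Reactants: 4 (S)-1-[4-(benzyloxy)phenyl]prop-2-en-1-ol; 9 tert-butyl (E)-3-[4-(benzyloxy)-3-bromophenyl]allyl carbonate
Product: 12 (S)-1-[4-(benzyloxy)phenyl]allyl (R)-1-[4-(benzyloxy)-3-bromophenyl]allyl ether, via lithium (S)-1-arylallyl alkoxide 10 (not isolated), via copper (S)-1-arylallyl alkoxide 11 (not isolated)
Conditions: 4 (1.5 equiv), n-BuLi, THF, 0 °C; CuI, rt; then 9, [Ir(cod)Cl]2 (2 mol%), (Ra,R,R)-L1 (4 mol%), THF, rt; L1 = O,O'-[(R)-1,1'-binaphthyl-2,2'-diyl] N,N-bis[(R)-1-phenylethyl]phosphoramidite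
Reagents that add atoms: none
Why: Iridium-catalysed branch-selective asymmetric allylic etherification with a soft copper alkoxide should deliver oxygen to the aryl-bearing allyl terminus of the cyclometalated iridium–phosphoramidite allyl complex, so that the catalyst sets the new C2 centre as (R) irrespective of the (S) centre in the nucleophile, while the organolithium only ever meets the bromine-free alcohol.

Step 7
Reactants: 12 (S)-1-[4-(benzyloxy)phenyl]allyl (R)-1-[4-(benzyloxy)-3-bromophenyl]allyl ether
Product: 13 (2R,3R,4S,5S)-2-[4-(benzyloxy)-3-bromophenyl]-5-[4-(benzyloxy)phenyl]-3,4-dimethyltetrahydrofuran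
Conditions: Mn(dpm)3 (10 mol%; dpm = 2,2,6,6-tetramethylheptane-3,5-dionate), PhSiH3 (2 equiv), t-BuOOH (1.5 equiv), i-PrOH/THF, 0.01 M, 22 °C, Ar
Reagents that add atoms: none
Why: A manganese hydride generated from Mn(dpm)3 and the silane should transfer a hydrogen atom to the CH2 terminus of either vinyl group, the secondary radical so formed (a 3-oxahex-5-enyl radical) adds to the internal carbon of the other vinyl group to make C3–C4, and the exocyclic primary radical takes up a second hydrogen atom to become the second methyl group. The closest known reaction type is the metal-hydride hydrogen-atom-transfer hydrogenative cyclisation of 1,6-dienes under Mukaiyama-type conditions. The tetrahydrofuran ring closes in the 5-exo-trig mode. The acceptor carbon is controlled by the chair-like transition state in which the aryl groups at C2 and C5 are both pseudo-equatorial, which puts its CH2 (the future methyl) trans to both aryl groups; the radical carbon is controlled by the 1,5-cis preference of 1-substituted hexenyl radicals together with avoidance of the neighbouring aryl group, which puts its methyl cis to the other methyl and trans to the adjacent aryl. The step needs ring closure to outrun reduction, 1,2-aryl shift and hydrogen loss of the first radical, which the fast closure of the oxygen-containing chain, the low standing hydride concentration and high dilution should secure; no regioselective initiation is needed because the pseudo-symmetric ether gives the same bond and the same relative configuration from either vinyl group, and the aryl bromide and benzyl ethers are inert.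

Step 8
Reactants: 14 1-(benzyloxy)-4-iodobenzene; 15 propyne
Product: 16 1-(benzyloxy)-4-(prop-1-yn-1-yl)benzene
Conditions: PdCl2(PPh3)2 (2 mol%), CuI (4 mol%), Et3N, THF, rt, sealed vessel (propyne as THF solution)
Reagents that add atoms: none
Why: Sonogashira coupling of an aryl iodide with a terminal alkyne should proceed at room temperature and leave the benzyl ether untouched.

Step 9
Reactants: 16 1-(benzyloxy)-4-(prop-1-yn-1-yl)benzene
Product: 17 (Z)-2-{1-[4-(benzyloxy)phenyl]prop-1-en-2-yl}-4,4,5,5-tetramethyl-1,3,2-dioxaborolane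
Conditions: CuCl (5 mol%), P(p-tol)3 (6 mol%), NaOt-Bu (10 mol%), B2pin2 (1.1 equiv), MeOH (2 equiv), THF, rt
Reagents that add atoms: bis(pinacolato)diboron (B2pin2), CC1(C)OB(OC1(C)C)B1OC(C)(C)C(C)(C)O1
Why: Copper-catalysed protoboration of an aryl alkyl alkyne should add copper and boron syn, with copper at the aryl-bearing carbon and boron at the methyl-bearing carbon, and protonolysis with retention then leaves boron trans to the aryl group.

Step 10
Reactants: 13 (2R,3R,4S,5S)-2-[4-(benzyloxy)-3-bromophenyl]-5-[4-(benzyloxy)phenyl]-3,4-dimethyltetrahydrofuran; 17 (Z)-2-{1-[4-(benzyloxy)phenyl]prop-1-en-2-yl}-4,4,5,5-tetramethyl-1,3,2-dioxaborolane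
Product: 18 (2R,3R,4S,5S)-2-{4-(benzyloxy)-3-[(E)-1-(4-(benzyloxy)phenyl)prop-1-en-2-yl]phenyl}-5-[4-(benzyloxy)phenyl]-3,4-dimethyltetrahydrofuran
Conditions: Pd(OAc)2 (5 mol%), SPhos (10 mol%), K3PO4, toluene/H2O (10:1), 80 °C
Reagents that add atoms: none
Why: Suzuki–Miyaura coupling with a bulky electron-rich biarylphosphine should join the ortho-alkoxy aryl bromide to the alkenyl boronate with retention of alkene geometry, giving the (E)-1,2-diarylpropene without touching the ring stereocentres.

Step 11
Reactants: 18 (2R,3R,4S,5S)-2-{4-(benzyloxy)-3-[(E)-1-(4-(benzyloxy)phenyl)prop-1-en-2-yl]phenyl}-5-[4-(benzyloxy)phenyl]-3,4-dimethyltetrahydrofuran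
Product: 19 (2R,3R,4S,5S)-2-{4-(benzyloxy)-3-[(R)-1-(4-(benzyloxy)phenyl)propan-2-yl]phenyl}-5-[4-(benzyloxy)phenyl]-3,4-dimethyltetrahydrofuran
Conditions: [Ir(cod)(L2)]BArF (2 mol%), H2 (50 bar), CH2Cl2, 25 °C; L2 = (S)-4-tert-butyl-2-[2-(di-o-tolylphosphanyl)phenyl]-4,5-dihydrooxazole, BArF = tetrakis[3,5-bis(trifluoromethyl)phenyl]borate
Reagents that add atoms: none
Why: Iridium-catalysed asymmetric hydrogenation of an unfunctionalised trisubstituted (E)-1,2-diarylpropene with a cationic phosphinooxazoline complex should add hydrogen to one alkene face under ligand control, setting the (R) side-chain centre, while benzyl ethers and the remote ring centres are unaffected.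

Step 12
Reactants: 19 (2R,3R,4S,5S)-2-{4-(benzyloxy)-3-[(R)-1-(4-(benzyloxy)phenyl)propan-2-yl]phenyl}-5-[4-(benzyloxy)phenyl]-3,4-dimethyltetrahydrofuran
Product: 20 (2R,3R,4S,5S)-2-{4-hydroxy-3-[(R)-1-(4-hydroxyphenyl)propan-2-yl]phenyl}-5-(4-hydroxyphenyl)-3,4-dimethyltetrahydrofuran (CNP0232576.1)
Conditions: H2 (1 atm), 10% Pd/C, EtOAc, rt, stopped as soon as debenzylation is complete
Reagents that add atoms: none
Why: Hydrogenolysis of the three aryl benzyl ethers over palladium on carbon in a neutral aprotic solvent should be much faster than cleavage of the benzylic C–O bonds of the ring and touches no stereocentre.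

**Compound list**

1 | 4-(benzyloxy)benzaldehyde | O=Cc1ccc(OCc2ccccc2)cc1 | starting material
2 | vinylmagnesium bromide | C=C[Mg]Br | starting material
3 | rac-1-[4-(benzyloxy)phenyl]prop-2-en-1-ol | C=CC(O)c1ccc(OCc2ccccc2)cc1 | intermediate
4 | (S)-1-[4-(benzyloxy)phenyl]prop-2-en-1-ol | C=C[C@H](O)c1ccc(OCc2ccccc2)cc1 | intermediate
5 | 4-(benzyloxy)-3-bromobenzaldehyde | O=Cc1ccc(OCc2ccccc2)c(Br)c1 | starting material
6 | ethyl (triphenylphosphoranylidene)acetate | CCOC(=O)C=P(c1ccccc1)(c1ccccc1)c1ccccc1 | starting material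
7 | ethyl (E)-3-[4-(benzyloxy)-3-bromophenyl]prop-2-enoate | CCOC(=O)/C=C/c1ccc(OCc2ccccc2)c(Br)c1 | intermediate
8 | (E)-3-[4-(benzyloxy)-3-bromophenyl]prop-2-en-1-ol | OC/C=C/c1ccc(OCc2ccccc2)c(Br)c1 | intermediate
9 | tert-butyl (E)-3-[4-(benzyloxy)-3-bromophenyl]allyl carbonate | CC(C)(C)OC(=O)OC/C=C/c1ccc(OCc2ccccc2)c(Br)c1 | intermediate
10 | lithium (S)-1-[4-(benzyloxy)phenyl]prop-2-en-1-olate | [Li+].C=C[C@H]([O-])c1ccc(OCc2ccccc2)cc1 | intermediate (not isolated)
11 | copper (S)-1-[4-(benzyloxy)phenyl]prop-2-en-1-olate (monovalent copper) | C=C[C@H](O[Cu])c1ccc(OCc2ccccc2)cc1 | intermediate (not isolated)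
12 | (S)-1-[4-(benzyloxy)phenyl]allyl (R)-1-[4-(benzyloxy)-3-bromophenyl]allyl ether | C=C[C@@H](c1ccc(OCc2ccccc2)cc1)O[C@H](C=C)c1ccc(OCc2ccccc2)c(Br)c1 | intermediate
13 | (2R,3R,4S,5S)-2-[4-(benzyloxy)-3-bromophenyl]-5-[4-(benzyloxy)phenyl]-3,4-dimethyltetrahydrofuran | C[C@@H]1[C@H](C)[C@@H](c2ccc(OCc3ccccc3)cc2)O[C@H]1c1ccc(OCc2ccccc2)c(Br)c1 | intermediate
14 | 1-(benzyloxy)-4-iodobenzene | Ic1ccc(OCc2ccccc2)cc1 | starting material
15 | propyne | CC#C | starting material
16 | 1-(benzyloxy)-4-(prop-1-yn-1-yl)benzene | CC#Cc1ccc(OCc2ccccc2)cc1 | intermediate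
17 | (Z)-2-{1-[4-(benzyloxy)phenyl]prop-1-en-2-yl}-4,4,5,5-tetramethyl-1,3,2-dioxaborolane | C/C(B1OC(C)(C)C(C)(C)O1)=C\c1ccc(OCc2ccccc2)cc1 | intermediate
18 | (2R,3R,4S,5S)-2-{4-(benzyloxy)-3-[(E)-1-(4-(benzyloxy)phenyl)prop-1-en-2-yl]phenyl}-5-[4-(benzyloxy)phenyl]-3,4-dimethyltetrahydrofuran | C[C@@H]1[C@H](C)[C@@H](c2ccc(OCc3ccccc3)cc2)O[C@H]1c1ccc(OCc2ccccc2)c(/C(C)=C/c2ccc(OCc3ccccc3)cc2)c1 | intermediate
19 | (2R,3R,4S,5S)-2-{4-(benzyloxy)-3-[(R)-1-(4-(benzyloxy)phenyl)propan-2-yl]phenyl}-5-[4-(benzyloxy)phenyl]-3,4-dimethyltetrahydrofuran | C[C@@H]1[C@H](C)[C@@H](c2ccc(OCc3ccccc3)cc2)O[C@H]1c1ccc(OCc2ccccc2)c([C@H](C)Cc2ccc(OCc3ccccc3)cc2)c1 | intermediate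
20 | (2R,3R,4S,5S)-2-{4-hydroxy-3-[(R)-1-(4-hydroxyphenyl)propan-2-yl]phenyl}-5-(4-hydroxyphenyl)-3,4-dimethyltetrahydrofuran (CNP0232576.1) | C[C@@H]1[C@H](C)[C@@H](c2ccc(O)cc2)O[C@H]1c1ccc(O)c([C@H](C)Cc2ccc(O)cc2)c1 | target

**Step count**

Total: 12 steps. Longest linear sequence: 8 steps (5 → 7 → 8 → 9 → 12 → 13 → 18 → 19 → 20, steps 3, 4, 5, 6, 7, 10, 11, 12).

**Steps most likely to fail**

Step 7. The first radical may be reduced before it closes the ring. Hydrogen-atom transfer to the monosubstituted vinyl groups may also be slow enough that the weak benzylic allylic C–H bonds of the ether are attacked instead. The fallback generates the same C3 radical by halogen abstraction; it sets out from 4 and 5 and comes back at 13. Wittig reaction of 5 with ethyltriphenylphosphonium bromide and KOt-Bu should give 1-(benzyloxy)-2-bromo-4-(prop-1-en-1-yl)benzene F1, whose alkene geometry is immaterial. Iodoetherification of F1 with alcohol 4 and N-iodosuccinimide (CH2Cl2, −40 °C) should place the alkoxy group at the benzylic carbon and iodine at the methyl-bearing carbon. After chromatographic removal of the epimer at the benzylic ether carbon, which this step does not control, this gives (S)-1-[4-(benzyloxy)phenyl]allyl (1S)-1-[4-(benzyloxy)-3-bromophenyl]-2-iodopropyl ether F2. Bu3SnH with Et3B/air in toluene at 0 °C (Ueno–Stork-type haloether cyclisation) then abstracts the alkyl iodide ahead of the aryl bromide, and the radical closes 5-exo through the same transition state to 13.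

Step 11. Turnover may stall or face selection may be poor, because the ortho benzyloxy group twists the aryl ring out of the alkene plane and can bind iridium. The fallback sets the centre by hydroboration instead; it sets out from 13 and comes back at 19. Suzuki–Miyaura coupling of 13 with isopropenylboronic acid pinacol ester (Pd(OAc)2, SPhos, K3PO4) should give (2R,3R,4S,5S)-2-[4-(benzyloxy)-3-(prop-1-en-2-yl)phenyl]-5-[4-(benzyloxy)phenyl]-3,4-dimethyltetrahydrofuran F3. Catalytic asymmetric anti-Markovnikov hydroboration of this 1,1-disubstituted aryl alkene (CoCl2 complex of a chiral iminopyridine-oxazoline ligand, NaBHEt3, pinacolborane) should give (2R,3R,4S,5S)-2-{4-(benzyloxy)-3-[(R)-1-(4,4,5,5-tetramethyl-1,3,2-dioxaborolan-2-yl)propan-2-yl]phenyl}-5-[4-(benzyloxy)phenyl]-3,4-dimethyltetrahydrofuran F4. B-alkyl Suzuki–Miyaura coupling of the primary boronate with 14 (Pd(OAc)2, RuPhos, K3PO4, toluene/H2O, 90 °C) then gives 19; the centre is not involved in this coupling.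

Step 6. The hindered secondary alkoxide may transesterify the carbonate, branched selectivity may erode, or catalyst control may be incomplete in a mismatched pairing. The fallback takes both centres from resolved alcohols and joins them stereospecifically; it sets out from 5, uses the copper alkoxide 11 made from 4, and comes back at 12. Addition of 2 to 5 should give rac-1-[4-(benzyloxy)-3-bromophenyl]prop-2-en-1-ol F5. The same lipase resolution acetylates the (R)-enantiomer to (R)-1-[4-(benzyloxy)-3-bromophenyl]allyl acetate F6, which is separated. Methanolysis (K2CO3, MeOH) gives (R)-1-[4-(benzyloxy)-3-bromophenyl]prop-2-en-1-ol F7, and Boc2O under the conditions of step 5 gives tert-butyl (R)-1-[4-(benzyloxy)-3-bromophenyl]allyl carbonate F8. Rhodium-catalysed allylic etherification of F8 with 11 (RhCl(PPh3)3 modified with P(OMe)3, THF, 0 °C to rt) is regioselective for the branched ether and proceeds with net retention, so it should give 12.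

**Further compounds**

F1 | step 7 | 1-(benzyloxy)-2-bromo-4-(prop-1-en-1-yl)benzene (E/Z mixture) | CC=Cc1ccc(OCc2ccccc2)c(Br)c1
F2 | step 7 | (S)-1-[4-(benzyloxy)phenyl]allyl (1S)-1-[4-(benzyloxy)-3-bromophenyl]-2-iodopropyl ether (either configuration at the iodine-bearing carbon) | C=C[C@@H](c1ccc(OCc2ccccc2)cc1)O[C@H](C(C)I)c1ccc(OCc2ccccc2)c(Br)c1
F3 | step 11 | (2R,3R,4S,5S)-2-[4-(benzyloxy)-3-(prop-1-en-2-yl)phenyl]-5-[4-(benzyloxy)phenyl]-3,4-dimethyltetrahydrofuran | C[C@@H]1[C@H](C)[C@@H](c2ccc(OCc3ccccc3)cc2)O[C@H]1c1ccc(OCc2ccccc2)c(C(C)=C)c1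
F4 | step 11 | (2R,3R,4S,5S)-2-{4-(benzyloxy)-3-[(R)-1-(4,4,5,5-tetramethyl-1,3,2-dioxaborolan-2-yl)propan-2-yl]phenyl}-5-[4-(benzyloxy)phenyl]-3,4-dimethyltetrahydrofuran | C[C@@H]1[C@H](C)[C@@H](c2ccc(OCc3ccccc3)cc2)O[C@H]1c1ccc(OCc2ccccc2)c([C@H](C)CB2OC(C)(C)C(C)(C)O2)c1
F5 | step 6 | rac-1-[4-(benzyloxy)-3-bromophenyl]prop-2-en-1-ol | C=CC(O)c1ccc(OCc2ccccc2)c(Br)c1
F6 | step 6 | (R)-1-[4-(benzyloxy)-3-bromophenyl]allyl acetate | C=C[C@@H](OC(C)=O)c1ccc(OCc2ccccc2)c(Br)c1
F7 | step 6 | (R)-1-[4-(benzyloxy)-3-bromophenyl]prop-2-en-1-ol | C=C[C@@H](O)c1ccc(OCc2ccccc2)c(Br)c1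
F8 | step 6 | tert-butyl (R)-1-[4-(benzyloxy)-3-bromophenyl]allyl carbonate | C=C[C@@H](OC(=O)OC(C)(C)C)c1ccc(OCc2ccccc2)c(Br)c1
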